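**Strategy**

The route rests on cutting the C-14–C-19 bond of cyclohexane ring C and the C-23–O bond of oxepane ring D in the hydroxy-bearing half. The key step exploits that the trans ring fusion C-18(H)(O)/C-19(Me) and the O–C-23Me2–C-22H(OH) unit are the imprint of two (S)-configured trisubstituted epoxides five atoms apart, and that C-14/C-15 is a masked (Z)-2-(silylmethyl) alkene. One silyl-triflate-triggered cascade on an open-chain precursor, which already carries the finished diacetoxy bicycle (rings A and B), closes ring D through an epoxonium ion and then ring C, sets C-14 and C-19, and leaves a C-15 methylene for the equatorial tertiary acetate.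

Key step: step 12

Numbering (squalene type, used throughout): C-1 to C-24 along the chain, starting in the diacetoxy half. C-2/C-23 = CMe2–O, C-3/C-22 = CH–O, C-6/C-19 = angular C–Me, C-7/C-18 = ring-fusion CH–O, C-10/C-15 = C(Me)OAc, C-11/C-14 = ring CH, C-12/C-13 = ethylene bridge. Ring A = oxepane (O, C-2 to C-7), ring B = cyclohexane (C-6 to C-11), ring C = cyclohexane (C-14 to C-19), ring D = oxepane (O, C-18 to C-23).

Remark on the chemistry: the two halves differ only at the C(Me)OAc carbon (10R, axial acetate; 15S, equatorial acetate). C-10 is therefore brought in as a stereocentre of the open chain, and C-15 is made after ring closure.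

Assumption: the L-fructose-derived enantiomer of the Shi ketone is available (commercial or from L-sorbose); (2E,6E)-farnesol and (E)-geranylacetone are commercial.

**Route**

Step 1
Reactants: 1 (2E,6E)-farnesol
Product: 2 (2R,3R)-2,3-epoxyfarnesol
Conditions: Ti(OiPr)4 (cat.), D-(−)-diethyl tartrate (cat.), t-BuOOH, 4 Å MS, CH2Cl2, −20 °C
Reagents that add atoms: tert-butyl hydroperoxide, CC(C)(C)OO
Why: Sharpless asymmetric epoxidation: the titanium–tartrate complex oxidises only the allylic 2,3-alkene, and the D-tartrate delivers oxygen to the face that gives the 2R,3R epoxide (the tertiary carbon is the future C-10).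

Step 2
Reactants: 2 (2R,3R)-2,3-epoxyfarnesol
Product: 4 (3R,6E)-nerolidol, via epoxy iodide 3 (not isolated)
Conditions: PPh3, I2, imidazole, THF, 0 °C; then Zn dust, AcOH, 0 °C → rt
Reagents that add atoms: iodine, II (its atom is carried only by 3)
Why: Appel iodination of the primary alcohol followed by zinc-induced reductive opening of the epoxy iodide (1,3-transposition) should give the tertiary allylic alcohol; the C–O bond at the tertiary carbon is never broken, so the 3R centre is retained.

Step 3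
Reactants: 4 (3R,6E)-nerolidol
Product: 5 (3R,6E)-nerolidyl acetate
Conditions: Ac2O, Et3N, DMAP, CH2Cl2, rt
Reagents that add atoms: acetic anhydride, CC(=O)OC(C)=O
Why: DMAP-catalysed acylation of the tertiary allylic alcohol is easy at this unhindered open-chain stage and fixes the later axial C-10 acetate before ring B exists, with the stereocentre untouched.

Step 4
Reactants: 5 (3R,6E)-nerolidyl acetate
Product: 6 (3R,6S,7S,10S)-6,7:10,11-diepoxy-6,7,10,11-tetrahydronerolidyl acetate
Conditions: L-fructose-derived Shi ketone (cat.), Oxone (2KHSO5·KHSO4·K2SO4), K2CO3, Bu4NHSO4, MeCN–DMM–aq. Na2B4O7 buffer, 0 °C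
Reagents that add atoms: potassium peroxymonosulfate, [K+].[O-]S(=O)(=O)OO
Why: Shi asymmetric epoxidation: the chiral dioxirane oxidises only the two electron-rich trisubstituted alkenes (the vinyl group next to the acetoxy carbon is inert) and, under reagent control, should give the S configuration at C-3, C-6 and C-7.

Step 5
Reactants: 6 diepoxy nerolidyl acetate
Product: 7 (2E,4R)-4-methyl-6-[(2S,3S)-3-methyl-3-{2-[(2S)-3,3-dimethyloxiran-2-yl]ethyl}oxiran-2-yl]-1-(trimethylsilyl)hex-2-en-4-yl acetate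
Conditions: allyltrimethylsilane (5 equiv), second-generation Hoveyda–Grubbs catalyst (5 mol%), CH2Cl2, 40 °C
Reagents that add atoms: allyltrimethylsilane, C=CC[Si](C)(C)C
Why: Olefin cross-metathesis: the hindered vinyl group cannot homodimerise and is captured by the ruthenium alkylidene formed from the excess allylsilane, the quaternary neighbour enforcing the E alkene; no stereocentre is touched.

Step 6
Reactants: 7 allylsilane diepoxide
Product: 9 (3S,5aS,6S,7R,9aS)-6-ethenyl-3-hydroxy-2,2,5a,7-tetramethyldecahydro-1-benzoxepin-7-yl acetate, via trimethylsilyl ether 8 (not isolated)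
Conditions: Me3SiOTf (1.2 equiv), 2,6-di-tert-butyl-4-methylpyridine (DTBMP), CH2Cl2, −78 °C; then 1 M HCl, THF, 0 °C
Reagents that add atoms: trimethylsilyl triflate, C[Si](C)(C)OS(=O)(=O)C(F)(F)F (its silyl group is carried only by 8)
Why: Silyl-triflate-promoted tandem oxa-/carbacyclisation of a 1,5-diepoxide: the oxygen of the 6,7-epoxide opens the silylated 2,3-epoxide at C-2, and the epoxonium ion is opened at C-6 with inversion by C-11 of the allylsilane (6-exo for the alkene, chair transition state with the alkenyl arm pseudo-equatorial and the preset C-10 acetoxy group axial), the β-silyl cation collapsing to the vinyl group, while C-3 and C-7 keep the epoxide configuration.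

Step 7
Reactants: 9 bicyclic alcohol
Product: 10 (3S,5aS,6S,7R,9aS)-6-ethenyl-2,2,5a,7-tetramethyldecahydro-1-benzoxepine-3,7-diyl diacetate
Conditions: Ac2O, pyridine, DMAP (cat.), rt
Reagents that add atoms: acetic anhydride, CC(=O)OC(C)=O
Why: Standard DMAP-catalysed acetylation of the secondary C-3 hydroxyl, which also distinguishes it from the C-22 oxygen that the key step will deliver as a silyl ether.

Step 8
Reactants: 11 (E)-geranylacetone
Product: 13 (5E)-6,10-dimethylundeca-5,9-dien-1-yne, via enol phosphate 12 (not isolated)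
Conditions: LDA (LiN(iPr)2), THF, −78 °C; ClP(O)(OEt)2; then LDA (2.3 equiv), −78 °C → rt; aq. NH4Cl
Reagents that add atoms: diethyl chlorophosphate, CCOP(=O)(Cl)OCC (carried only by 12)
Why: Kinetic deprotonation at the methyl group, O-phosphorylation and base-induced elimination of the terminal enol phosphate convert the methyl ketone into the terminal alkyne without touching the E alkene.

Step 9
Reactants: 13 enyne
Product: 15 (1Z,5E)-1-bromo-6,10-dimethyl-2-[(trimethylsilyl)methyl]undeca-1,5,9-triene, via alkenylcopper 14 (not isolated)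
Conditions: Me3SiCH2MgCl, CuBr·SMe2, Et2O–Me2S, −40 °C; add 13, −25 → 0 °C; then NBS, THF, −40 °C
Reagents that add atoms: (trimethylsilyl)methylmagnesium chloride, C[Si](C)(C)C[Mg]Cl; CuBr·SMe2, [Cu]Br.CSC (copper is carried only by 14); N-bromosuccinimide, BrN1C(=O)CCC1=O
Why: Normant-type syn-carbocupration of the terminal alkyne places the silylmethyl group on the inner carbon and copper cis to it on the terminal carbon, and bromination of the alkenylcopper with retention should give the Z bromoalkene (future C-13 cis to CH2SiMe3 and trans to C-16).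

Step 10
Reactants: 15 bromoalkene
Product: 16 {(2Z)-3-bromo-2-[2-((2S,3S)-3-methyl-3-{2-[(2S)-3,3-dimethyloxiran-2-yl]ethyl}oxiran-2-yl)ethyl]prop-2-en-1-yl}trimethylsilane
Conditions: L-fructose-derived Shi ketone (cat.), Oxone (2KHSO5·KHSO4·K2SO4), K2CO3, Bu4NHSO4, MeCN–DMM–aq. Na2B4O7 buffer, 0 °C
Reagents that add atoms: potassium peroxymonosulfate, [K+].[O-]S(=O)(=O)OO
Why: Shi asymmetric epoxidation as in step 4: only the two trialkyl-substituted alkenes react, because the bromo-substituted alkene is deactivated toward the electrophilic dioxirane and the C–Br bond is inert to it, and reagent control should give the 18S,19S and 22S epoxides.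

Step 11
Reactants: 10 vinyl diacetate; 16 bromoalkene diepoxide
Product: 18 (3S,5aS,6S,7R,9aS)-6-{(3Z)-4-[(trimethylsilyl)methyl]-6-[(2S,3S)-3-methyl-3-{2-[(2S)-3,3-dimethyloxiran-2-yl]ethyl}oxiran-2-yl]hex-3-en-1-yl}-2,2,5a,7-tetramethyldecahydro-1-benzoxepine-3,7-diyl diacetate, via alkylborane 17 (not isolated)
Conditions: 9-BBN, THF, rt; then 16, Pd(dppf)Cl2 (cat.), AsPh3, Cs2CO3, DMF–H2O, 50 °C
Reagents that add atoms: 9-borabicyclo[3.3.1]nonane, B1C2CCCC1CCC2 (boron is carried only by 17)
Why: B-alkyl Suzuki–Miyaura coupling: 9-BBN adds anti-Markovnikov to the only alkene of 10 (boron on C-13), and the alkylborane couples with the bromoalkene with retention of the Z geometry under conditions that spare acetates, epoxides and the allylsilane.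

Step 12
Reactants: 18 cascade precursor
Product: 19 (3S,5aS,6S,7R,9aS)-6-{2-[(3S,5aS,6R,9aS)-3-(tert-butyldimethylsilyloxy)-2,2,5a-trimethyl-7-methylidenedecahydro-1-benzoxepin-6-yl]ethyl}-2,2,5a,7-tetramethyldecahydro-1-benzoxepine-3,7-diyl diacetate
Conditions: t-BuMe2SiOTf (1.5 equiv), DTBMP (2 equiv), CH2Cl2, −78 °C
Reagents that add atoms: tert-butyldimethylsilyl triflate, CC(C)(C)[Si](C)(C)OS(=O)(=O)C(F)(F)F
Why: The silyl triflate silylates the less hindered terminal 22,23-epoxide, its tertiary carbon C-23 is attacked by the oxygen of the 18,19-epoxide to give a bicyclic epoxonium ion, the tertiary carbon C-19 of this ion is attacked anti to oxygen by C-14 of the allylsilane, and the β-silyl cation at C-15 gives up Me3Si+ to triflate, which leaves the exocyclic methylene. The closest known reaction type is the silyl-triflate-promoted tandem oxa-/carbacyclisation of 1,5-diepoxides with π-nucleophile terminators, joined to the allylsilane termination of cation–olefin cyclisations. Ring D closes by endo opening of the activated epoxide at its tertiary carbon (C-23–O bond), the oxepane being complete when the C-19–O bond of the epoxonium ion breaks, and ring C closes last by 6-endo attack (endo for both the alkene and the epoxonium ion) through a chair transition state. C-22 and C-18 keep the configuration of the epoxides, C-19 is inverted by the anti opening (trans ring fusion, axial methyl), and C-14 is set by the Z alkene geometry, which holds C-13 trans to C-16 and hence equatorial in the chair. The step needs activation of the terminal before the internal epoxide, oxygen attack before carbon attack, and termination without proton loss; the bulk of the tert-butyldimethylsilyl group, the five-atom spacing of the epoxides, the methyl groups that steer each opening to the tertiary carbon and the β-effect of silicon (one alkene isomer, no acid set free, base buffer) should secure these, while the acetates of rings A and B are poor nucleophiles and should not ionise at −78 °C.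

Step 13
Reactants: 19 methylidene silyl ether
Product: 20 (3S,5aS,6S,7R,9aS)-6-{2-[(3S,5aS,6S,7S,9aS)-3-(tert-butyldimethylsilyloxy)-7-hydroxy-2,2,5a,7-tetramethyldecahydro-1-benzoxepin-6-yl]ethyl}-2,2,5a,7-tetramethyldecahydro-1-benzoxepine-3,7-diyl diacetate
Conditions: Mn(dpm)3 (cat.), PhSiH3, O2 (1 atm), i-PrOH–CH2Cl2, 0 °C → rt
Reagents that add atoms: dioxygen, O=O
Why: Mukaiyama hydration (hydrogen-atom transfer to the 1,1-disubstituted alkene, Markovnikov): the tertiary C-15 radical should be captured by O2 from the equatorial α face because the axial approach is blocked by the syn-axial C-19 methyl, which gives the 15S alcohol with axial methyl and leaves acetates and the silyl ether untouched.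

Step 14
Reactants: 20 tertiary alcohol
Product: 21 (3S,5aS,6S,7R,9aS)-6-{2-[(3S,5aS,6S,7S,9aS)-7-acetoxy-3-(tert-butyldimethylsilyloxy)-2,2,5a,7-tetramethyldecahydro-1-benzoxepin-6-yl]ethyl}-2,2,5a,7-tetramethyldecahydro-1-benzoxepine-3,7-diyl diacetate
Conditions: Ac2O, DMAP, Et3N, CH2Cl2, 40 °C
Reagents that add atoms: acetic anhydride, CC(=O)OC(C)=O
Why: DMAP-catalysed acetylation of the equatorial tertiary alcohol, the only free hydroxyl, completes the three acetates while C-22 stays silylated.

Step 15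
Reactants: 21 triacetate silyl ether
Product: 22 CNP0169816.1, (3S,5aS,6S,7R,9aS)-6-{2-[(3S,5aS,6S,7S,9aS)-7-acetoxy-3-hydroxy-2,2,5a,7-tetramethyldecahydro-1-benzoxepin-6-yl]ethyl}-2,2,5a,7-tetramethyldecahydro-1-benzoxepine-3,7-diyl diacetate
Conditions: HF·pyridine, THF–pyridine, 0 °C → rt
Reagents that add atoms: none
Why: Fluoride-induced cleavage of the Si–O bond (desilylation) frees the C-22 hydroxyl under mildly acidic conditions that should neither cleave nor shift the acetates.

**Compound list**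

1 | (2E,6E)-farnesol | OC/C=C(\C)CC/C=C(\C)CCC=C(C)C | starting material
2 | (2R,3R)-2,3-epoxyfarnesol | OC[C@H]1O[C@]1(C)CC/C=C(\C)CCC=C(C)C | intermediate
3 | (2S,3R)-2-(iodomethyl)-3-methyl-3-[(3E)-4,8-dimethylnona-3,7-dien-1-yl]oxirane | IC[C@H]1O[C@]1(C)CC/C=C(\C)CCC=C(C)C | intermediate (not isolated)
4 | (3R,6E)-nerolidol | C=C[C@](C)(O)CC/C=C(\C)CCC=C(C)C | intermediate
5 | (3R,6E)-nerolidyl acetate | C=C[C@](C)(OC(C)=O)CC/C=C(\C)CCC=C(C)C | intermediate
6 | (3R)-3-methyl-5-[(2S,3S)-3-methyl-3-{2-[(2S)-3,3-dimethyloxiran-2-yl]ethyl}oxiran-2-yl]pent-1-en-3-yl acetate | C=C[C@](C)(OC(C)=O)CC[C@@H]1O[C@@]1(C)CC[C@@H]1OC1(C)C | intermediate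
7 | (2E,4R)-4-methyl-6-[(2S,3S)-3-methyl-3-{2-[(2S)-3,3-dimethyloxiran-2-yl]ethyl}oxiran-2-yl]-1-(trimethylsilyl)hex-2-en-4-yl acetate | C[Si](C)(C)C/C=C/[C@](C)(OC(C)=O)CC[C@@H]1O[C@@]1(C)CC[C@@H]1OC1(C)C | intermediate
8 | trimethylsilyl ether of 9 (silyloxy group on C-3) | C[Si](C)(C)O[C@H]1CC[C@]2(C)[C@H](CC[C@@](C)(OC(C)=O)[C@H]2C=C)OC1(C)C | intermediate (not isolated)
9 | (3S,5aS,6S,7R,9aS)-6-ethenyl-3-hydroxy-2,2,5a,7-tetramethyldecahydro-1-benzoxepin-7-yl acetate | O[C@H]1CC[C@]2(C)[C@H](CC[C@@](C)(OC(C)=O)[C@H]2C=C)OC1(C)C | intermediate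
10 | (3S,5aS,6S,7R,9aS)-6-ethenyl-2,2,5a,7-tetramethyldecahydro-1-benzoxepine-3,7-diyl diacetate | CC(=O)O[C@H]1CC[C@]2(C)[C@H](CC[C@@](C)(OC(C)=O)[C@H]2C=C)OC1(C)C | intermediate
11 | (E)-geranylacetone, (5E)-6,10-dimethylundeca-5,9-dien-2-one | CC(=O)CC/C=C(\C)CCC=C(C)C | starting material
12 | diethyl (5E)-6,10-dimethylundeca-1,5,9-trien-2-yl phosphate | C=C(OP(=O)(OCC)OCC)CC/C=C(\C)CCC=C(C)C | intermediate (not isolated)
13 | (5E)-6,10-dimethylundeca-5,9-dien-1-yne | C#CCC/C=C(\C)CCC=C(C)C | intermediate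
14 | [(1Z,5E)-6,10-dimethyl-2-[(trimethylsilyl)methyl]undeca-1,5,9-trien-1-yl]copper | [Cu]/C=C(\C[Si](C)(C)C)CC/C=C(\C)CCC=C(C)C | intermediate (not isolated)
15 | (1Z,5E)-1-bromo-6,10-dimethyl-2-[(trimethylsilyl)methyl]undeca-1,5,9-triene | Br/C=C(\C[Si](C)(C)C)CC/C=C(\C)CCC=C(C)C | intermediate
16 | {(2Z)-3-bromo-2-[2-((2S,3S)-3-methyl-3-{2-[(2S)-3,3-dimethyloxiran-2-yl]ethyl}oxiran-2-yl)ethyl]prop-2-en-1-yl}trimethylsilane | Br/C=C(\C[Si](C)(C)C)CC[C@@H]1O[C@@]1(C)CC[C@@H]1OC1(C)C | intermediate
17 | B-alkyl-9-BBN derivative of 10 (boron on C-13) | CC(=O)O[C@H]1CC[C@]2(C)[C@H](CC[C@@](C)(OC(C)=O)[C@H]2CCB2C3CCCC2CCC3)OC1(C)C | intermediate (not isolated)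
18 | cascade precursor: diacetoxy bicycle (rings A and B) carrying on C-11 the (3Z)-4-[(trimethylsilyl)methyl]hex-3-enyl chain that ends in the (18S,19S,22S)-diepoxide | CC(=O)O[C@H]1CC[C@]2(C)[C@H](CC[C@@](C)(OC(C)=O)[C@H]2CC/C=C(\C[Si](C)(C)C)CC[C@@H]2O[C@@]2(C)CC[C@@H]2OC2(C)C)OC1(C)C | intermediate
19 | bis-bicycle with C-15 methylidene and C-22 tert-butyldimethylsilyl ether (name as in step 12) | CC(=O)O[C@H]1CC[C@]2(C)[C@H](CC[C@@](C)(OC(C)=O)[C@H]2CC[C@H]2[C@]3(C)CC[C@H](O[Si](C)(C)C(C)(C)C)C(C)(C)O[C@H]3CCC2=C)OC1(C)C | intermediate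
20 | (15S)-tertiary alcohol, C-22 silyl ether, C-3 and C-10 acetates (name as in step 13) | CC(=O)O[C@H]1CC[C@]2(C)[C@H](CC[C@@](C)(OC(C)=O)[C@H]2CC[C@H]2[C@]3(C)CC[C@H](O[Si](C)(C)C(C)(C)C)C(C)(C)O[C@H]3CC[C@]2(C)O)OC1(C)C | intermediate
21 | C-3, C-10, C-15 triacetate, C-22 tert-butyldimethylsilyl ether (name as in step 14) | CC(=O)O[C@H]1CC[C@]2(C)[C@H](CC[C@@](C)(OC(C)=O)[C@H]2CC[C@H]2[C@]3(C)CC[C@H](O[Si](C)(C)C(C)(C)C)C(C)(C)O[C@H]3CC[C@]2(C)OC(C)=O)OC1(C)C | intermediate
22 | CNP0169816.1 (name as in step 15) | CC(=O)O[C@H]1CC[C@]2(C)[C@H](CC[C@@](C)(OC(C)=O)[C@H]2CC[C@H]2[C@]3(C)CC[C@H](O)C(C)(C)O[C@H]3CC[C@]2(C)OC(C)=O)OC1(C)C | target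

**Step count and risks**

Total step count: 15 (steps 1–7 for the diacetoxy bicycle, steps 8–10 for the bromoalkene diepoxide, steps 11–15 after the union).
Longest linear sequence: 12 steps (1–7 and 11–15, from farnesol).

Steps most likely to fail:

1. Step 6. The silyl triflate may ionise the tertiary allylic acetate (vinylogous loss of the silyl group to a diene) faster than it activates the terminal epoxide, and the closure in the exo mode may show poor facial selectivity at C-11. The fallback sets out from (E)-geranylacetone (11) and comes back at the bicyclic alcohol 9; it closes ring B in the endo mode with C-10 still trigonal and makes C-10 afterwards. Carboxylation of 11 (NaH, dimethyl carbonate) gives the β-keto ester F1. Chelation-controlled triflation (aq. LiOH, Tf2O) gives the (Z)-enol triflate F2, and Shi epoxidation as in step 4 gives the diepoxy triflate F3. Pd(PPh3)4-catalysed coupling with Me3SiCH2MgCl gives the (Z)-allylsilane ester F4, and iBu2AlH (−78 °C) gives the allylic alcohol F5. t-BuMe2SiOTf (2.5 equiv)/DTBMP silylates the primary hydroxyl and triggers the cascade, in which the Z alkene places C-12 equatorial, to give the bis-silyl ether F6 with a C-10 methylene. Ozonolysis (O3, then PPh3) gives the ketone F7. MeMgBr/CeCl3 adds from the equatorial face, the axial approach being blocked by the C-6 methyl, to give the axial tertiary alcohol F8. Acetylation (Ac2O, DMAP, 50 °C) gives the acetate F9, and HF·pyridine removes both silyl groups to give the diol F10. TEMPO/PhI(OAc)2 oxidises only the primary alcohol to the aldehyde F11, and Wittig methylenation (Ph3P=CH2, −78 °C) gives 9.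

2. Step 12. The very nucleophilic allylsilane may open the silyl-activated internal epoxide directly (monocyclisation without the oxepane), or lose its silyl group by protodesilylation before the cascade. The fallback sets out from the enyne 13 (with the alkylborane 17 as partner) and comes back at the tertiary alcohol 20; it uses the silicon-free, less nucleophilic terminator of the parent polyene cyclisations. Zirconium-catalysed methylalumination of 13 (Me3Al, Cp2ZrCl2; then NBS) gives the (E)-bromoalkene F12, and Shi epoxidation gives the diepoxide F13. Suzuki–Miyaura coupling with 17 gives the methyl-substituted cascade precursor F14. The same t-BuMe2SiOTf/DTBMP cascade, now ended by loss of a proton from the C-15 cation, gives 19 together with its ring-alkene isomer F15. Mukaiyama hydration of the mixture under the conditions of step 13 converges on 20, because both alkenes give the same tertiary C-15 radical.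

3. Step 13. Capture of the C-15 radical by O2 may show poor facial selectivity and give a mixture of C-15 epimers. The fallback sets out from 19 and comes back at 21. mCPBA (NaHCO3, CH2Cl2, 0 °C) epoxidises the methylene from the equatorial α face to give the spiro-epoxide F16. LiAlH4 opens it at the CH2 carbon and at the same time removes the two acetates to give the triol F17. Ac2O/DMAP (50 °C) acetylates all three hydroxyls to give 21.

Further compounds

F1 | step 6 | methyl (6E)-7,11-dimethyl-3-oxododeca-6,10-dienoate | COC(=O)CC(=O)CC/C=C(\C)CCC=C(C)C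
F2 | step 6 | methyl (2Z,6E)-7,11-dimethyl-3-(trifluoromethylsulfonyloxy)dodeca-2,6,10-trienoate | COC(=O)/C=C(\OS(=O)(=O)C(F)(F)F)CC/C=C(\C)CCC=C(C)C
F3 | step 6 | methyl (2Z)-5-[(2S,3S)-3-methyl-3-{2-[(2S)-3,3-dimethyloxiran-2-yl]ethyl}oxiran-2-yl]-3-(trifluoromethylsulfonyloxy)pent-2-enoate | COC(=O)/C=C(\OS(=O)(=O)C(F)(F)F)CC[C@@H]1O[C@@]1(C)CC[C@@H]1OC1(C)C
F4 | step 6 | methyl (2Z)-5-[(2S,3S)-3-methyl-3-{2-[(2S)-3,3-dimethyloxiran-2-yl]ethyl}oxiran-2-yl]-3-[(trimethylsilyl)methyl]pent-2-enoate | COC(=O)/C=C(\C[Si](C)(C)C)CC[C@@H]1O[C@@]1(C)CC[C@@H]1OC1(C)C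
F5 | step 6 | (2Z)-5-[(2S,3S)-3-methyl-3-{2-[(2S)-3,3-dimethyloxiran-2-yl]ethyl}oxiran-2-yl]-3-[(trimethylsilyl)methyl]pent-2-en-1-ol | OC/C=C(\C[Si](C)(C)C)CC[C@@H]1O[C@@]1(C)CC[C@@H]1OC1(C)C
F6 | step 6 | bicycle (rings A and B) with C-10 methylidene, C-3 and C-12 tert-butyldimethylsilyl ethers, ring stereocentres as in 9 | CC(C)(C)[Si](C)(C)O[C@H]1CC[C@]2(C)[C@H](CCC(=C)[C@H]2CO[Si](C)(C)C(C)(C)C)OC1(C)C
F7 | step 6 | C-10 ketone of the bis-silyl ether | CC(C)(C)[Si](C)(C)O[C@H]1CC[C@]2(C)[C@H](CCC(=O)[C@H]2CO[Si](C)(C)C(C)(C)C)OC1(C)C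
F8 | step 6 | (10R)-tertiary alcohol (axial hydroxyl) of the bis-silyl ether | CC(C)(C)[Si](C)(C)O[C@H]1CC[C@]2(C)[C@H](CC[C@@](C)(O)[C@H]2CO[Si](C)(C)C(C)(C)C)OC1(C)C
F9 | step 6 | C-10 acetate of the bis-silyl ether | CC(C)(C)[Si](C)(C)O[C@H]1CC[C@]2(C)[C@H](CC[C@@](C)(OC(C)=O)[C@H]2CO[Si](C)(C)C(C)(C)C)OC1(C)C
F10 | step 6 | (3S,5aS,6R,7R,9aS)-3-hydroxy-6-(hydroxymethyl)-2,2,5a,7-tetramethyldecahydro-1-benzoxepin-7-yl acetate | O[C@H]1CC[C@]2(C)[C@H](CC[C@@](C)(OC(C)=O)[C@H]2CO)OC1(C)C
F11 | step 6 | (3S,5aS,6S,7R,9aS)-6-formyl-3-hydroxy-2,2,5a,7-tetramethyldecahydro-1-benzoxepin-7-yl acetate | O[C@H]1CC[C@]2(C)[C@H](CC[C@@](C)(OC(C)=O)[C@H]2C=O)OC1(C)C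
F12 | step 12 | (1E,5E)-1-bromo-2,6,10-trimethylundeca-1,5,9-triene | Br/C=C(\C)CC/C=C(\C)CCC=C(C)C
F13 | step 12 | (2S,3S)-2-[(3E)-4-bromo-3-methylbut-3-en-1-yl]-3-methyl-3-{2-[(2S)-3,3-dimethyloxiran-2-yl]ethyl}oxirane | Br/C=C(\C)CC[C@@H]1O[C@@]1(C)CC[C@@H]1OC1(C)C
F14 | step 12 | analogue of 18 with methyl in place of the (trimethylsilyl)methyl group (3E alkene) | CC(=O)O[C@H]1CC[C@]2(C)[C@H](CC[C@@](C)(OC(C)=O)[C@H]2CC/C=C(\C)CC[C@@H]2O[C@@]2(C)CC[C@@H]2OC2(C)C)OC1(C)C
F15 | step 12 | isomer of 19 with the ring alkene C-15=C-16 and a C-15 methyl group | CC(=O)O[C@H]1CC[C@]2(C)[C@H](CC[C@@](C)(OC(C)=O)[C@H]2CC[C@H]2[C@]3(C)CC[C@H](O[Si](C)(C)C(C)(C)C)C(C)(C)O[C@H]3CC=C2C)OC1(C)C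
F16 | step 13 | spiro-epoxide of 19 at C-15 (oxygen on the equatorial α face) | CC(=O)O[C@H]1CC[C@]2(C)[C@H](CC[C@@](C)(OC(C)=O)[C@H]2CC[C@H]2[C@]3(C)CC[C@H](O[Si](C)(C)C(C)(C)C)C(C)(C)O[C@H]3CC[C@@]24CO4)OC1(C)C
F17 | step 13 | C-3, C-10, C-15 triol with the C-22 tert-butyldimethylsilyl ether | O[C@H]1CC[C@]2(C)[C@H](CC[C@@](C)(O)[C@H]2CC[C@H]2[C@]3(C)CC[C@H](O[Si](C)(C)C(C)(C)C)C(C)(C)O[C@H]3CC[C@]2(C)O)OC1(C)C
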